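**Retrosynthetic overview**
- The C1' ester is cut last (Steglich disconnection) to shikonin and 3-acetoxy-3-methylbutanoic acid.
- The strategy rests on ring A (C5–C8): it carries only the two peri hydroxyls at C5 and C8, hydrogens at C6 and C7, and no carbon substituent. It is therefore cut at C4a–C5 and C8a–C8 into a chiral 2-substituted benzoquinone (ring B with the complete side chain) and 1,4-bis(trimethylsilyloxy)cyclohexa-1,3-diene.
- The CH2–CH2 unit of the diene is a temporary ethano bridge. After enolisation and oxidation to the quinone level it is expelled as ethylene (Alder–Rickert), since at that level the extrusion creates a complete benzene ring.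
- The quinone comes from 2-bromo-1,4-dimethoxybenzene and the Weinreb amide of 4-methylpent-3-enoic acid; C1' is set by reagent-controlled ketone reduction and never enters a reacting system afterwards.
- Ring order: ring B is bought as the arene, ring A is closed in the key step and aromatised two steps later.

Key step: step 7

Assumption: bis-silylation of cyclohexane-1,4-dione gives the conjugated 1,3-diene together with its unconjugated 1,4-isomer; only the conjugated isomer can act as a diene, so the distilled mixture is used in excess and the isomer is a spectator.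

**Step 1**
Reactants: 1 4-methylpent-3-enoic acid
Product: 3 N-methoxy-N,4-dimethylpent-3-enamide, via 1-(4-methylpent-3-enoyl)imidazole 2 (not isolated)
Conditions: CDI, CH2Cl2, rt; then MeNHOMe·HCl, rt
Reagents that add atoms: N,O-dimethylhydroxylamine hydrochloride, CNOC.Cl
Why: Carbonyldiimidazole activation to the acyl imidazolide followed by aminolysis is a standard amide coupling that should leave the trisubstituted alkene in its β,γ position.

**Step 2**
Reactants: 3 N-methoxy-N,4-dimethylpent-3-enamide; 4 2-bromo-1,4-dimethoxybenzene
Product: 6 1-(2,5-dimethoxyphenyl)-4-methylpent-3-en-1-one, via (2,5-dimethoxyphenyl)lithium 5 (not isolated)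
Conditions: 4, n-BuLi, THF, −78 °C; then 3, −78 → 0 °C; aq NH4Cl
Reagents that add atoms: none
Why: Bromine–lithium exchange and addition to the Weinreb amide give a chelated tetrahedral adduct that releases the ketone only on work-up (Weinreb ketone synthesis), so over-addition is avoided and the alkene should stay out of conjugation.

**Step 3**
Reactants: 6 1-(2,5-dimethoxyphenyl)-4-methylpent-3-en-1-one
Product: 7 (R)-1-(2,5-dimethoxyphenyl)-4-methylpent-3-en-1-ol
Conditions: (+)-DIP-Cl [(+)-B-chlorodiisopinocampheylborane, from (−)-α-pinene], THF, −25 °C; then CH3CHO, 0 °C → rt; aq NaOH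
Reagents that add atoms: none
Why: Asymmetric ketone reduction with B-chlorodiisopinocampheylborane transfers hydride through a six-membered boat-like transition state with the aryl group as the large substituent, so this enantiomer of the reagent should set C1' as (R), as it does for aryl alkyl ketones in general, and the alkene is inert to it.

**Step 4**
Reactants: 7 (R)-1-(2,5-dimethoxyphenyl)-4-methylpent-3-en-1-ol
Product: 8 (R)-tert-butyl{[1-(2,5-dimethoxyphenyl)-4-methylpent-3-enyl]oxy}dimethylsilane
Conditions: TBSCl, imidazole, DMF, rt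
Reagents that add atoms: tert-butyldimethylsilyl chloride, CC(C)(C)[Si](C)(C)Cl
Why: Imidazole-promoted silylation of a secondary benzylic alcohol is routine and does not touch the C1'–O bond, so the configuration is retained.

**Step 5**
Reactants: 8 (R)-tert-butyl{[1-(2,5-dimethoxyphenyl)-4-methylpent-3-enyl]oxy}dimethylsilane
Product: 9 (R)-2-[1-(tert-butyldimethylsilyloxy)-4-methylpent-3-enyl]-1,4-benzoquinone
Conditions: (NH4)2Ce(NO3)6 (2.2 equiv), MeCN/H2O, 0 °C, short reaction time
Reagents that add atoms: water, O
Why: Oxidative demethylation by tetravalent cerium proceeds by two one-electron oxidations of the electron-rich arene with ipso attack of water and loss of two molecules of methanol; the arene is oxidised far more easily than the alkene, and a short time at 0 °C should preserve the silyl ether.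

**Step 6**
Reactants: 10 cyclohexane-1,4-dione
Product: 11 1,4-bis(trimethylsilyloxy)cyclohexa-1,3-diene
Conditions: Me3SiCl, Et3N, DMF, 80 °C; pentane extraction, distillation
Reagents that add atoms: chlorotrimethylsilane, C[Si](C)(C)Cl
Why: Double silyl enol ether formation under equilibrating amine/chlorosilane conditions; the second enolisation removes the doubly activated proton that is both α to the carbonyl and allylic, which leads to the conjugated diene.

**Step 7**
Reactants: 9 (R)-2-[1-(tert-butyldimethylsilyloxy)-4-methylpent-3-enyl]-1,4-benzoquinone; 11 1,4-bis(trimethylsilyloxy)cyclohexa-1,3-diene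
Product: 12 6-[(R)-1-(tert-butyldimethylsilyloxy)-4-methylpent-3-enyl]-1,4-bis(trimethylsilyloxy)-1,4,4a,8a-tetrahydro-1,4-ethanonaphthalene-5,8-dione (cis-fused; mixture of diastereomers at the four new centers)
Conditions: 11 (excess), PhMe, rt → 45 °C, Ar, dark; volatiles removed under high vacuum, crude used
Reagents that add atoms: none
Why: This is a concerted, asynchronous, normal-demand [4+2] cycloaddition between the s-cis-locked diene, whose HOMO is raised by two silyloxy donors, and the quinone LUMO, forming C4a–C5 and C8a–C8 (target numbering) in one suprafacial event. The closest known reaction type is the Diels–Alder addition of 1-alkoxy- and silyloxy-cyclohexa-1,3-dienes to benzoquinones that is followed by Alder–Rickert aromatisation. Ring A is closed as a six-membered carbocycle by intermolecular cycloaddition across the two oxygenated diene termini, which leaves it as a bicyclo[2.2.2]octene with the CH2–CH2 unit as a temporary bridge. The four new centers (C4a and C8a cis by suprafacial addition, the bridgeheads fixed by the bicycle, endo approach expected) are controlled only relative to each other and not relative to C1', which is acceptable because all four become sp2 in steps 8 and 9. The step needs site selectivity for the unsubstituted C=C of 9 over the C=C bearing the branched silyloxyalkyl group, which is secured by the steric shielding and slight electronic deactivation of the substituted double bond, while the constitutional symmetry of the diene removes any regiochemical question. Cycloaddition must also outrun hydrogen transfer from the diene to the quinone, which the mild temperature, the modest oxidising power of an alkylbenzoquinone and the excess of diene should favour.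

**Step 8**
Reactants: 12 Diels–Alder adduct
Product: 14 6-[(R)-1-(tert-butyldimethylsilyloxy)-4-methylpent-3-enyl]-1,4-bis(trimethylsilyloxy)-1,4-dihydro-1,4-ethanonaphthalene-5,8-dione, via hydroquinone tautomer 13 (not isolated)
Conditions: Et3N (0.3 equiv), CH2Cl2, 0 °C → rt; then Ag2O, Na2SO4, rt
Reagents that add atoms: none
Why: Amine-catalysed double enolisation of the ene-dione is driven by aromatisation to the hydroquinone, and Ag2O then dehydrogenates it to the quinone under neutral aprotic conditions that keep the bridgehead trimethylsilyl ethers; the quinone level is chosen so that the coming ethylene loss creates a full benzene ring.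

**Step 9**
Reactants: 14 quinone-fused bicyclo[2.2.2]octadiene
Product: 15 2-[(R)-1-(tert-butyldimethylsilyloxy)-4-methylpent-3-enyl]-5,8-bis(trimethylsilyloxy)-1,4-naphthoquinone
Conditions: PhMe, 110 °C, Ar (xylenes, 140 °C if slow); crude used
Reagents that add atoms: none
Why: Alder–Rickert retro-[4+2]: the ethano bridge leaves as ethylene because ring A becomes aromatic, the two bridgehead silyloxy groups assist cleavage and end up as the aryl silyl ethers at C5 and C8.

**Step 10**
Reactants: 15 silylated naphthoquinone
Product: 16 shikonin, (R)-5,8-dihydroxy-2-(1-hydroxy-4-methylpent-3-enyl)-1,4-naphthoquinone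
Conditions: Bu4NF, AcOH, THF, 0 °C → rt
Reagents that add atoms: none
Why: Fluoride cleaves the two aryl trimethylsilyl ethers at once and the secondary tert-butyldimethylsilyl ether more slowly; acetic acid buffering keeps the naphthazarin from standing as its base-sensitive phenolate, and C1' is not touched.

**Step 11**
Reactants: 17 3-hydroxy-3-methylbutanoic acid
Product: 19 3-acetoxy-3-methylbutanoic acid, via acetic 3-acetoxy-3-methylbutanoic anhydride 18 (not isolated)
Conditions: AcCl (excess, neat), 0 °C → rt; evaporate; THF/H2O, rt
Reagents that add atoms: acetyl chloride, CC(=O)Cl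
Why: Acetyl chloride acetylates the tertiary alcohol without base, which avoids β-elimination, and the mixed anhydride formed at the carboxyl group is hydrolysed selectively at its less hindered acetyl carbonyl on aqueous treatment.

**Step 12**
Reactants: 16 shikonin; 19 3-acetoxy-3-methylbutanoic acid
Product: 20 (R)-1-(5,8-dihydroxy-1,4-dioxo-1,4-dihydronaphthalen-2-yl)-4-methylpent-3-enyl 3-acetoxy-3-methylbutanoate (target)
Conditions: DCC, DMAP (cat.), CH2Cl2, 0 °C → rt
Reagents that add atoms: none
Why: Steglich esterification acylates the secondary side-chain hydroxyl selectively because the two peri phenols are tied up in hydrogen bonds to the quinone carbonyls, and since the C1'–O bond is not broken the (R) configuration is retained.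

**Compound list**
1 | 4-methylpent-3-enoic acid | CC(C)=CCC(=O)O | starting material
2 | 1-(4-methylpent-3-enoyl)imidazole | CC(C)=CCC(=O)n1ccnc1 | intermediate (not isolated)
3 | N-methoxy-N,4-dimethylpent-3-enamide | CC(C)=CCC(=O)N(C)OC | intermediate
4 | 2-bromo-1,4-dimethoxybenzene | COc1ccc(OC)c(Br)c1 | starting material
5 | (2,5-dimethoxyphenyl)lithium | [Li]c1cc(OC)ccc1OC | intermediate (not isolated)
6 | 1-(2,5-dimethoxyphenyl)-4-methylpent-3-en-1-one | COc1ccc(OC)c(c1)C(=O)CC=C(C)C | intermediate
7 | (R)-1-(2,5-dimethoxyphenyl)-4-methylpent-3-en-1-ol | O[C@H](CC=C(C)C)c1cc(OC)ccc1OC | intermediate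
8 | (R)-tert-butyl{[1-(2,5-dimethoxyphenyl)-4-methylpent-3-enyl]oxy}dimethylsilane | CC(C)(C)[Si](C)(C)O[C@H](CC=C(C)C)c1cc(OC)ccc1OC | intermediate
9 | (R)-2-[1-(tert-butyldimethylsilyloxy)-4-methylpent-3-enyl]-1,4-benzoquinone | CC(C)(C)[Si](C)(C)O[C@H](CC=C(C)C)C1=CC(=O)C=CC1=O | intermediate (key-step precursor)
10 | cyclohexane-1,4-dione | O=C1CCC(=O)CC1 | starting material
11 | 1,4-bis(trimethylsilyloxy)cyclohexa-1,3-diene | C[Si](C)(C)OC1=CC=C(O[Si](C)(C)C)CC1 | intermediate (key-step precursor)
12 | 6-[(R)-1-(tert-butyldimethylsilyloxy)-4-methylpent-3-enyl]-1,4-bis(trimethylsilyloxy)-1,4,4a,8a-tetrahydro-1,4-ethanonaphthalene-5,8-dione, cis-fused, diastereomer mixture at the new centers | CC(C)(C)[Si](C)(C)O[C@H](CC=C(C)C)C1=CC(=O)C2C(C1=O)C1(O[Si](C)(C)C)C=CC2(O[Si](C)(C)C)CC1 | intermediate (key-step product)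
13 | 6-[(R)-1-(tert-butyldimethylsilyloxy)-4-methylpent-3-enyl]-1,4-bis(trimethylsilyloxy)-1,4-dihydro-1,4-ethanonaphthalene-5,8-diol | CC(C)(C)[Si](C)(C)O[C@H](CC=C(C)C)c1cc(O)c2c(c1O)C1(O[Si](C)(C)C)C=CC2(O[Si](C)(C)C)CC1 | intermediate (not isolated)
14 | 6-[(R)-1-(tert-butyldimethylsilyloxy)-4-methylpent-3-enyl]-1,4-bis(trimethylsilyloxy)-1,4-dihydro-1,4-ethanonaphthalene-5,8-dione | CC(C)(C)[Si](C)(C)O[C@H](CC=C(C)C)C1=CC(=O)C2=C(C1=O)C1(O[Si](C)(C)C)C=CC2(O[Si](C)(C)C)CC1 | intermediate
15 | 2-[(R)-1-(tert-butyldimethylsilyloxy)-4-methylpent-3-enyl]-5,8-bis(trimethylsilyloxy)-1,4-naphthoquinone | CC(C)(C)[Si](C)(C)O[C@H](CC=C(C)C)C1=CC(=O)c2c(O[Si](C)(C)C)ccc(O[Si](C)(C)C)c2C1=O | intermediate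
16 | shikonin, (R)-5,8-dihydroxy-2-(1-hydroxy-4-methylpent-3-enyl)-1,4-naphthoquinone | O[C@H](CC=C(C)C)C1=CC(=O)c2c(O)ccc(O)c2C1=O | intermediate
17 | 3-hydroxy-3-methylbutanoic acid | CC(C)(O)CC(=O)O | starting material
18 | acetic 3-acetoxy-3-methylbutanoic anhydride | CC(=O)OC(C)(C)CC(=O)OC(C)=O | intermediate (not isolated)
19 | 3-acetoxy-3-methylbutanoic acid | CC(=O)OC(C)(C)CC(=O)O | intermediate
20 | (R)-1-(5,8-dihydroxy-1,4-dioxo-1,4-dihydronaphthalen-2-yl)-4-methylpent-3-enyl 3-acetoxy-3-methylbutanoate | CC(=O)OC(C)(C)CC(=O)O[C@H](CC=C(C)C)C1=CC(=O)c2c(O)ccc(O)c2C1=O | target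

**Step count**
Total: 12 steps. Longest linear sequence: 10 steps (steps 1–5, 7–10 and 12).

**Steps most likely to fail**

1. Step 7 (key cycloaddition). Hydrogen transfer from the dihydroaromatic diene to the quinone may compete with cycloaddition, bond formation at the two fully substituted diene termini may be slow, and loss of a bridgehead silyl group at the β-silyloxy ketone stage may trigger retro-aldol opening of the bicycle. Fallback, setting out from 9 and returning at 16: the quinone is combined in CH2Cl2 at −20 °C → rt with 2,5-bis(trimethylsilyloxy)furan F1 (made from succinic anhydride with Me3SiCl, Et3N and catalytic ZnCl2), an aromatic diene that cannot be dehydrogenated. This should give the oxygen-bridged adduct 6-[(R)-1-(tert-butyldimethylsilyloxy)-4-methylpent-3-enyl]-1,4-bis(trimethylsilyloxy)-1,4,4a,8a-tetrahydro-1,4-epoxynaphthalene-5,8-dione F2. On dilute acid work-up its two bridgehead silyl ketals collapse to the 5,8-diketone, which tautomerises to the naphthazarin without any extrusion or oxidation, giving O-tert-butyldimethylsilyl shikonin F3. Bu4NF/AcOH as in step 10 then gives shikonin 16.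

2. Step 9 (ethylene extrusion). The retro-[4+2] may be too slow at temperatures the silylated quinone tolerates, so that silyl loss and reactions between the quinone and the side-chain alkene take over. Fallback, setting out from 12 and returning at 16 (it also bypasses step 8): the adduct is enolised and trapped with Me3SiCl/Et3N as the thermally robust aromatic tetrakis(silyl ether) 6-[(R)-1-(tert-butyldimethylsilyloxy)-4-methylpent-3-enyl]-1,4,5,8-tetrakis(trimethylsilyloxy)-1,4-dihydro-1,4-ethanonaphthalene F4. This is heated in o-dichlorobenzene at 180–200 °C, or passed through a flash-vacuum pyrolysis tube, to expel ethylene and give 2-[(R)-1-(tert-butyldimethylsilyloxy)-4-methylpent-3-enyl]-1,4,5,8-tetrakis(trimethylsilyloxy)naphthalene F5. Bu4NF/AcOH then liberates (R)-2-(1-hydroxy-4-methylpent-3-enyl)naphthalene-1,4,5,8-tetrol F6, which is not isolated and is oxidised by air during work-up to shikonin 16.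

3. Step 5 (quinone formation). The acidic cerium oxidant may cleave the silyl ether or attack the trisubstituted alkene before demethylation is complete. Fallback, setting out from 8 and returning at 9: anodic oxidation of 8 at a Pt anode in KOH/MeOH at 0 °C should give the quinone bis(dimethyl ketal) (R)-tert-butyl{[4-methyl-1-(3,3,6,6-tetramethoxycyclohexa-1,4-dienyl)pent-3-enyl]oxy}dimethylsilane F7 under basic conditions that the silyl ether tolerates. Mild hydrolysis (aqueous AcOH in acetone, rt) then releases quinone 9.

**Further compounds**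
F1 | step 7 | 2,5-bis(trimethylsilyloxy)furan | C[Si](C)(C)Oc1ccc(O[Si](C)(C)C)o1
F2 | step 7 | 6-[(R)-1-(tert-butyldimethylsilyloxy)-4-methylpent-3-enyl]-1,4-bis(trimethylsilyloxy)-1,4,4a,8a-tetrahydro-1,4-epoxynaphthalene-5,8-dione | CC(C)(C)[Si](C)(C)O[C@H](CC=C(C)C)C1=CC(=O)C2C(C1=O)C1(O[Si](C)(C)C)C=CC2(O[Si](C)(C)C)O1
F3 | step 7 | O-tert-butyldimethylsilyl shikonin | CC(C)(C)[Si](C)(C)O[C@H](CC=C(C)C)C1=CC(=O)c2c(O)ccc(O)c2C1=O
F4 | step 9 | 6-[(R)-1-(tert-butyldimethylsilyloxy)-4-methylpent-3-enyl]-1,4,5,8-tetrakis(trimethylsilyloxy)-1,4-dihydro-1,4-ethanonaphthalene | CC(C)(C)[Si](C)(C)O[C@H](CC=C(C)C)c1cc(O[Si](C)(C)C)c2c(c1O[Si](C)(C)C)C1(O[Si](C)(C)C)C=CC2(O[Si](C)(C)C)CC1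
F5 | step 9 | 2-[(R)-1-(tert-butyldimethylsilyloxy)-4-methylpent-3-enyl]-1,4,5,8-tetrakis(trimethylsilyloxy)naphthalene | CC(C)(C)[Si](C)(C)O[C@H](CC=C(C)C)c1cc(O[Si](C)(C)C)c2c(O[Si](C)(C)C)ccc(O[Si](C)(C)C)c2c1O[Si](C)(C)C
F6 | step 9 | (R)-2-(1-hydroxy-4-methylpent-3-enyl)naphthalene-1,4,5,8-tetrol | O[C@H](CC=C(C)C)c1cc(O)c2c(O)ccc(O)c2c1O
F7 | step 5 | (R)-tert-butyl{[4-methyl-1-(3,3,6,6-tetramethoxycyclohexa-1,4-dienyl)pent-3-enyl]oxy}dimethylsilane | CC(C)(C)[Si](C)(C)O[C@H](CC=C(C)C)C1=CC(OC)(OC)C=CC1(OC)OC
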